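**Retrosynthetic overview**
- The target is the 2-(3,4-dihydroxyphenyl)ethyl ester of elenolic acid. The last step unmasks the catechol (silyl ethers) and the C3 aldehyde (dimethyl acetal) together.
- The dihydropyran is the only ring built (after a transient oxirane). It is closed late by a proposed alkoxide/methyl propiolate oxa-Michael–Michael annulation onto an (E)-enoate, which forms O1–C6 and C4–C5 and sets C4.
- The enoate comes from cross-metathesis of a vinyl acetal with the acrylate of the protected hydroxytyrosol.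
- Key step: a semipinacol 1,2-vinyl shift of a Sharpless-derived 2,3-epoxy alcohol turns a linear C6 chain into the branched 2-vinyl-3-oxybutanal; it forms C3–C4, sets C3 and keeps C2.
- The aryl fragment is made from catechol by bromination, silylation, lithiation/oxirane opening and acryloylation.

Assumption: racemic (4E)-hexa-1,4-dien-3-ol is taken as purchasable; step 5 is a kinetic resolution, so its yield cannot exceed 50%.

**Step 1**
Reactants: 1 benzene-1,2-diol (catechol)
Product: 2 4-bromobenzene-1,2-diol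
Conditions: NBS (1.0 equiv), HBF4·OEt2, MeCN, −30 °C → rt
Reagents that add atoms: N-bromosuccinimide, O=C1CCC(=O)N1Br
Why: Electrophilic aromatic bromination of the electron-rich ring goes para to one hydroxyl and stops at the monobromide; no stereocentre is involved.

**Step 2**
Reactants: 2 4-bromobenzene-1,2-diol
Product: 3 4-bromo-1,2-bis[(tert-butyldimethylsilyl)oxy]benzene
Conditions: t-BuMe2SiCl (2.3 equiv), imidazole, DMF, rt
Reagents that add atoms: tert-butyldimethylsilyl chloride, CC(C)(C)[Si](C)(C)Cl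
Why: Standard silyl ether formation masks both phenols for the organolithium and base steps and allows fluoride removal at the end.

**Step 3**
Reactants: 3 4-bromo-1,2-bis[(tert-butyldimethylsilyl)oxy]benzene; 4 oxirane
Product: 6 2-{3,4-bis[(tert-butyldimethylsilyl)oxy]phenyl}ethan-1-ol, via aryllithium 5 (not isolated)
Conditions: n-BuLi (1.05 equiv), THF, −78 °C; then oxirane (3 equiv), BF3·OEt2 (1.1 equiv), −78 °C → rt; then H2O
Reagents that add atoms: none
Why: Bromine–lithium exchange gives an aryllithium with no silyloxy group ortho to the metal (so no silyl migration), which opens the BF3-activated epoxide to the 2-arylethanol.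

**Step 4**
Reactants: 6 2-{3,4-bis[(tert-butyldimethylsilyl)oxy]phenyl}ethan-1-ol; 7 prop-2-enoyl chloride
Product: 8 2-{3,4-bis[(tert-butyldimethylsilyl)oxy]phenyl}ethyl prop-2-enoate
Conditions: Et3N, CH2Cl2, 0 °C
Reagents that add atoms: none
Why: O-acylation of the primary alcohol by the acid chloride installs the final ester linkage as an acrylate ready for metathesis.

**Step 5**
Reactants: 9 (4E)-hexa-1,4-dien-3-ol (racemate)
Product: 10 (1S)-1-[(2S,3S)-3-methyloxiran-2-yl]prop-2-en-1-ol
Conditions: Ti(OiPr)4 (0.10 equiv), L-(+)-diisopropyl tartrate (0.15 equiv), t-BuOOH (0.55 equiv), 4 Å molecular sieves, CH2Cl2, −20 °C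
Reagents that add atoms: tert-butyl hydroperoxide, CC(C)(C)OO
Why: Sharpless kinetic resolution: with L-(+)-tartrate only the (S)-alcohol is epoxidized, at its faster trans-propenyl alkene, to the erythro (2S,3S)-epoxide, which fixes the future C2 and (after inversion) C3, while the (R)-dienol is left behind.

**Step 6**
Reactants: 10 (1S)-1-[(2S,3S)-3-methyloxiran-2-yl]prop-2-en-1-ol
Product: 13 (2S,3S)-3-(dimethoxymethyl)pent-4-en-2-ol, via epoxy silyl ether 11 (not isolated), via silyloxy aldehyde 12 (not isolated)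
Conditions: Et3SiOTf (1.5 equiv), i-Pr2NEt (1.6 equiv), 4 Å molecular sieves, CH2Cl2, −78 → −45 °C; then MeOH, HC(OMe)3, camphorsulfonic acid (0.3 equiv), −45 → 0 °C
Reagents that add atoms: trimethyl orthoformate, COC(OC)OC; methanol, CO
Why: Suzuki–Tsuchihashi-type semipinacol rearrangement: after in-flask O-silylation the silyl triflate activates the epoxide and the vinyl group shifts 1,2 from the carbinol carbon to the adjacent epoxide carbon anti to the breaking C–O bond (inversion there gives C3 = S, the methyl-bearing C–O bond is untouched so C2 stays S, and the carbinol carbon becomes the aldehyde); acidic methanol/orthoformate then acetalizes the labile α-vinyl aldehyde and removes the silyl group.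

**Step 7**
Reactants: 13 (2S,3S)-3-(dimethoxymethyl)pent-4-en-2-ol; 8 2-{3,4-bis[(tert-butyldimethylsilyl)oxy]phenyl}ethyl prop-2-enoate
Product: 14 2-{3,4-bis[(tert-butyldimethylsilyl)oxy]phenyl}ethyl (2E,4S,5S)-4-(dimethoxymethyl)-5-hydroxyhex-2-enoate
Conditions: second-generation Hoveyda–Grubbs catalyst [(H2IMes)Cl2Ru=CH(2-iPrOC6H4), 5 mol%], 13 (1.3 equiv), CH2Cl2, 40 °C
Reagents that add atoms: none
Why: Olefin cross-metathesis of the monosubstituted alkene with the acrylate gives the (E)-enoate under thermodynamic control; free hydroxyl, acetal and aryl silyl ethers are tolerated and no stereocentre is touched.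

**Step 8**
Reactants: 14 2-{3,4-bis[(tert-butyldimethylsilyl)oxy]phenyl}ethyl (2E,4S,5S)-4-(dimethoxymethyl)-5-hydroxyhex-2-enoate; 15 methyl prop-2-ynoate
Product: 19 methyl (2S,3S,4S)-4-[2-(2-{3,4-bis[(tert-butyldimethylsilyl)oxy]phenyl}ethoxy)-2-oxoethyl]-3-(dimethoxymethyl)-2-methyl-3,4-dihydro-2H-pyran-5-carboxylate, via potassium alkoxide 16 (not isolated), via allenolate 17 (not isolated), via ester enolate 18 (not isolated)
Conditions: KN(SiMe3)2 (1.0 equiv), THF (0.01 M), −78 °C; methyl prop-2-ynoate (1.1 equiv) added over 1 h, −78 → −30 °C; then AcOH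
Reagents that add atoms: none
Why: Proposed new method: the potassium alkoxide adds to the alkynoate (oxa-Michael) to give a β-alkoxy allenolate which, at high dilution and with little protic partner, is trapped by 6-exo-trig Michael addition to the tethered (E)-enoate before it is protonated, forming O1–C6, C4–C5 and the ring in one operation; a half-chair transition state with the C2 methyl equatorial and the C3 acetal and C4 enoate trans-diaxial (no allylic strain against the planar allenolate ester) should give the 3,4-trans (4S) product; the closest known reaction type is the base- or amine-mediated oxa-Michael/Michael annulation of 2-hydroxyaryl enones or nitroalkenes with alkynoates to 4H-chromene-3-carboxylates, not yet shown for an aliphatic secondary alkoxide with an enoate acceptor.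

**Step 9**
Reactants: 19 methyl (2S,3S,4S)-4-[2-(2-{3,4-bis[(tert-butyldimethylsilyl)oxy]phenyl}ethoxy)-2-oxoethyl]-3-(dimethoxymethyl)-2-methyl-3,4-dihydro-2H-pyran-5-carboxylate
Product: 20 methyl (2S,3S,4S)-4-{2-[2-(3,4-dihydroxyphenyl)ethoxy]-2-oxoethyl}-3-formyl-2-methyl-3,4-dihydro-2H-pyran-5-carboxylate
Conditions: 48% aq. HF, MeCN, 0 °C → rt (short contact time)
Reagents that add atoms: water, O
Why: Global deprotection: fluoride cleaves both aryl silyl ethers and the dilute aqueous acid hydrolyses the dimethyl acetal to the aldehyde, while the vinylogous carbonate and both esters are stable and the short cold exposure avoids enolization at C3.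

**Compound list**
1 | benzene-1,2-diol (catechol) | Oc1ccccc1O | starting material
2 | 4-bromobenzene-1,2-diol | Oc1ccc(Br)cc1O | intermediate
3 | 4-bromo-1,2-bis[(tert-butyldimethylsilyl)oxy]benzene | CC(C)(C)[Si](C)(C)Oc1ccc(Br)cc1O[Si](C)(C)C(C)(C)C | intermediate
4 | oxirane | C1CO1 | starting material
5 | {3,4-bis[(tert-butyldimethylsilyl)oxy]phenyl}lithium | [Li]c1ccc(O[Si](C)(C)C(C)(C)C)c(O[Si](C)(C)C(C)(C)C)c1 | intermediate (not isolated)
6 | 2-{3,4-bis[(tert-butyldimethylsilyl)oxy]phenyl}ethan-1-ol | OCCc1ccc(O[Si](C)(C)C(C)(C)C)c(O[Si](C)(C)C(C)(C)C)c1 | intermediate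
7 | prop-2-enoyl chloride | C=CC(Cl)=O | starting material
8 | 2-{3,4-bis[(tert-butyldimethylsilyl)oxy]phenyl}ethyl prop-2-enoate | C=CC(=O)OCCc1ccc(O[Si](C)(C)C(C)(C)C)c(O[Si](C)(C)C(C)(C)C)c1 | intermediate
9 | (4E)-hexa-1,4-dien-3-ol (racemate) | C=CC(O)/C=C/C | starting material
10 | (1S)-1-[(2S,3S)-3-methyloxiran-2-yl]prop-2-en-1-ol | C=C[C@H](O)[C@@H]1O[C@H]1C | intermediate
11 | triethyl{[(1S)-1-[(2R,3S)-3-methyloxiran-2-yl]prop-2-en-1-yl]oxy}silane | C=C[C@H](O[Si](CC)(CC)CC)[C@@H]1O[C@H]1C | intermediate (not isolated)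
12 | (2S,3S)-2-ethenyl-3-[(triethylsilyl)oxy]butanal | O=C[C@@H](C=C)[C@H](C)O[Si](CC)(CC)CC | intermediate (not isolated)
13 | (2S,3S)-3-(dimethoxymethyl)pent-4-en-2-ol | COC(OC)[C@@H](C=C)[C@H](C)O | intermediate
14 | 2-{3,4-bis[(tert-butyldimethylsilyl)oxy]phenyl}ethyl (2E,4S,5S)-4-(dimethoxymethyl)-5-hydroxyhex-2-enoate | COC(OC)[C@@H](/C=C/C(=O)OCCc1ccc(O[Si](C)(C)C(C)(C)C)c(O[Si](C)(C)C(C)(C)C)c1)[C@H](C)O | intermediate
15 | methyl prop-2-ynoate | C#CC(=O)OC | starting material
16 | potassium alkoxide of 14 | COC(OC)[C@@H](/C=C/C(=O)OCCc1ccc(O[Si](C)(C)C(C)(C)C)c(O[Si](C)(C)C(C)(C)C)c1)[C@H](C)[O-].[K+] | intermediate (not isolated)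
17 | potassium β-alkoxy allenolate (written as the C5 carbanion) | COC(OC)[C@@H](/C=C/C(=O)OCCc1ccc(O[Si](C)(C)C(C)(C)C)c(O[Si](C)(C)C(C)(C)C)c1)[C@H](C)OC=[C-]C(=O)OC.[K+] | intermediate (not isolated)
18 | potassium ester enolate of 19 | COC(=O)C1=CO[C@@H](C)[C@@H](C(OC)OC)[C@@H]1C=C([O-])OCCc1ccc(O[Si](C)(C)C(C)(C)C)c(O[Si](C)(C)C(C)(C)C)c1.[K+] | intermediate (not isolated)
19 | methyl (2S,3S,4S)-4-[2-(2-{3,4-bis[(tert-butyldimethylsilyl)oxy]phenyl}ethoxy)-2-oxoethyl]-3-(dimethoxymethyl)-2-methyl-3,4-dihydro-2H-pyran-5-carboxylate | COC(=O)C1=CO[C@@H](C)[C@@H](C(OC)OC)[C@@H]1CC(=O)OCCc1ccc(O[Si](C)(C)C(C)(C)C)c(O[Si](C)(C)C(C)(C)C)c1 | intermediate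
20 | methyl (2S,3S,4S)-4-{2-[2-(3,4-dihydroxyphenyl)ethoxy]-2-oxoethyl}-3-formyl-2-methyl-3,4-dihydro-2H-pyran-5-carboxylate | COC(=O)C1=CO[C@@H](C)[C@@H](C=O)[C@@H]1CC(=O)OCCc1ccc(O)c(O)c1 | target

**Step count**
Total: 9 steps. Longest linear sequence: 7 steps (1, 2, 3, 4, 7, 8, 9); the second branch is steps 5 and 6, joining at step 7.

**Three steps most likely to fail**

Step 8 (the proposed annulation). The allenolate may be protonated (by the acetylenic C–H or regenerated alcohol) before it cyclizes, or C4 may form with low selectivity. The fallback uses known chemistry, sets out from 14 and comes back at 19. Conjugate addition of 14 to methyl prop-2-ynoate with catalytic N-methylmorpholine in CH2Cl2 gives the (E)-β-alkoxyacrylate 2-{3,4-bis[(tert-butyldimethylsilyl)oxy]phenyl}ethyl (2E,4S,5S)-4-(dimethoxymethyl)-5-{[(1E)-3-methoxy-3-oxoprop-1-en-1-yl]oxy}hex-2-enoate F1. Bromine addition at −78 °C followed by Et3N gives the α-bromo-β-alkoxyacrylate 2-{3,4-bis[(tert-butyldimethylsilyl)oxy]phenyl}ethyl (2E,4S,5S)-5-{[(1Z)-2-bromo-3-methoxy-3-oxoprop-1-en-1-yl]oxy}-4-(dimethoxymethyl)hex-2-enoate F2. Bu3SnH/AIBN in benzene at 80 °C then generates the vinyl radical, which closes 6-exo-trig onto the enoate through the same chair arrangement to give 19.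

Step 6 (semipinacol shift and in-flask acetalization). Hydride migration could compete with vinyl migration, and the α-vinyl aldehyde is volatile and can isomerize. The fallback changes the order of the C–C bond-forming events and the migrating group; it sets out from 10 and comes back at 14. Cross-metathesis of 10 with 8 (same ruthenium catalyst) gives the epoxy alcohol 2-{3,4-bis[(tert-butyldimethylsilyl)oxy]phenyl}ethyl (2E,4S)-4-hydroxy-4-[(2S,3S)-3-methyloxiran-2-yl]but-2-enoate F3. Silylation with Me3SiCl/imidazole gives the isolated silyl ether 2-{3,4-bis[(tert-butyldimethylsilyl)oxy]phenyl}ethyl (2E,4S)-4-[(2R,3S)-3-methyloxiran-2-yl]-4-[(trimethylsilyl)oxy]but-2-enoate F4. BF3·OEt2 at −78 °C (the classical two-stage protocol) shifts the ester-bearing alkenyl group to give the non-volatile aldehyde 2-{3,4-bis[(tert-butyldimethylsilyl)oxy]phenyl}ethyl (2E,4S,5S)-4-formyl-5-[(trimethylsilyl)oxy]hex-2-enoate F5. HC(OMe)3/MeOH with pyridinium p-toluenesulfonate converts F5 into 14. This does not rescue the route if alkenyl migration itself fails.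

Step 9 (global unmasking). The free β-alkoxy aldehyde can enolize in acid and scramble C3, or C2 by retro-oxa-Michael/re-closure. The fallback separates the two deprotections so that the aldehyde never meets strong acid; it sets out from 19 and comes back at 20. Et3N·3HF in THF removes only the silyl groups to give the catechol acetal methyl (2S,3S,4S)-4-{2-[2-(3,4-dihydroxyphenyl)ethoxy]-2-oxoethyl}-3-(dimethoxymethyl)-2-methyl-3,4-dihydro-2H-pyran-5-carboxylate F6. Buffered hydrolysis with pyridinium p-toluenesulfonate in wet acetone then releases the aldehyde 20.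

**Further compounds**
F1 | step 8 | 2-{3,4-bis[(tert-butyldimethylsilyl)oxy]phenyl}ethyl (2E,4S,5S)-4-(dimethoxymethyl)-5-{[(1E)-3-methoxy-3-oxoprop-1-en-1-yl]oxy}hex-2-enoate | COC(OC)[C@@H](/C=C/C(=O)OCCc1ccc(O[Si](C)(C)C(C)(C)C)c(O[Si](C)(C)C(C)(C)C)c1)[C@H](C)O/C=C/C(=O)OC
F2 | step 8 | 2-{3,4-bis[(tert-butyldimethylsilyl)oxy]phenyl}ethyl (2E,4S,5S)-5-{[(1Z)-2-bromo-3-methoxy-3-oxoprop-1-en-1-yl]oxy}-4-(dimethoxymethyl)hex-2-enoate | COC(OC)[C@@H](/C=C/C(=O)OCCc1ccc(O[Si](C)(C)C(C)(C)C)c(O[Si](C)(C)C(C)(C)C)c1)[C@H](C)O/C=C(\Br)C(=O)OC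
F3 | step 6 | 2-{3,4-bis[(tert-butyldimethylsilyl)oxy]phenyl}ethyl (2E,4S)-4-hydroxy-4-[(2S,3S)-3-methyloxiran-2-yl]but-2-enoate | O=C(OCCc1ccc(O[Si](C)(C)C(C)(C)C)c(O[Si](C)(C)C(C)(C)C)c1)/C=C/[C@H](O)[C@@H]1O[C@H]1C
F4 | step 6 | 2-{3,4-bis[(tert-butyldimethylsilyl)oxy]phenyl}ethyl (2E,4S)-4-[(2R,3S)-3-methyloxiran-2-yl]-4-[(trimethylsilyl)oxy]but-2-enoate | O=C(OCCc1ccc(O[Si](C)(C)C(C)(C)C)c(O[Si](C)(C)C(C)(C)C)c1)/C=C/[C@H](O[Si](C)(C)C)[C@@H]1O[C@H]1C
F5 | step 6 | 2-{3,4-bis[(tert-butyldimethylsilyl)oxy]phenyl}ethyl (2E,4S,5S)-4-formyl-5-[(trimethylsilyl)oxy]hex-2-enoate | O=C[C@@H](/C=C/C(=O)OCCc1ccc(O[Si](C)(C)C(C)(C)C)c(O[Si](C)(C)C(C)(C)C)c1)[C@H](C)O[Si](C)(C)C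
F6 | step 9 | methyl (2S,3S,4S)-4-{2-[2-(3,4-dihydroxyphenyl)ethoxy]-2-oxoethyl}-3-(dimethoxymethyl)-2-methyl-3,4-dihydro-2H-pyran-5-carboxylate | COC(=O)C1=CO[C@@H](C)[C@@H](C(OC)OC)[C@@H]1CC(=O)OCCc1ccc(O)c(O)c1
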